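common to all: substrate 0.010 M; free catalyst 20 µM
- green: temperature 25 °C; the very flask that is asked about, followed so far
- teal: temperature 20 °C; run made earlier
- flask: temperature 25 °C; time 8.0 d

- green (time / d: target / %, substrate / %): 0.333: 12.5, 25.9; 1.04: 16.1, 2.0; 1.67: 16.0, 0.6; 3.00: 15.6, 0.3; 4.00: 16.3, 0; 5.00: 16.4, 0; 6.00: 16.6, 0.3
- teal (time / d: target / %, substrate / %): 0.333: 10.6, 52.1; 1.04: 19.1, 13.0; 1.67: 21.7, 3.0; 3.00: 21.5, 1.0; 4.00: 22.4, 0; 5.00: 21.7, 0; 6.00: 21.3, 0.3

(scatter of a reading: 0.5 percentage points)

- south-west: at 8.0 d add free catalyst, 100% of the amount charged, then wait 15 d
- north-west: at 8.0 d raise the temperature by 15 K, then wait 15 d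
- north-east: change nothing and wait 15 d more
- north: at 8.0 d add substrate, 50.0% of the amount charged, then wait 15 d

- the volume of additions can be left aside
- a reading or a percentage of target counts all its forms, free or not

- target, in percent of the substrate first charged, at 8.0 d
- the option that brings most further target ("none" if no option brings more than 2 percentage points) (south-west / north-west / north-east / north / none)
- target present, in percent of the substrate first charged, after south-west
- target present, in percent of the substrate first charged, after north-west

**The gap.** Target in the green flask holds at 16.2% from 3.00 d on, and I take that as my answer for 8.0 d. Substrate reads 0.3%, so 83.5% of the charge shows in neither column. The readings leave open whether fresh free catalyst can work on this gap, so I bracket south-west.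

**Lower bound.** If the gap is dead matter, south-west adds nothing and target stays at 16.2%.

**Upper bound.** Target can gain no more than the gap itself, which caps south-west at 99.7%. To tighten this, suppose instead that the gap is a pool that falls pseudo-first-order at a given [free catalyst], and reckon the fraction left. A charge then has a dose, minus the natural logarithm of the fraction of a standing pool it leaves. In the green flask the gap grows to 61.6% at 0.333 d and 81.9% at 1.04 d. Dividing the target gained in each interval by the mean gap and adding gives 0.456. An equal charge therefore leaves 63.4% of a standing pool, and the gain is 31 percentage points, which puts target near 46.8%. This is an estimate inside the bracket and no bound: if only part of the gap is reachable, the same target implies a larger dose, and the gain may come out on either side of this one.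

**The forecast.** It gives 16.2% now, 16.2% after south-west, 16.2% after north-west, and names north as best, “assuming the catalyst is still alive, which the clean decay suggests”. Its south-west value sits at my lower bound. I stake on south-west: an estimated 31 points against the 8 points it expects from north.

**The result.** The flask gives 16.1% now, 16.1% after north-west and 47.4% after south-west, a gain of 31 points, while north gains 0 points.

    substrate → intermediate (k = 3.20 × 10⁻⁵ /s, Ea = 100 kJ/mol)
    free catalyst + intermediate → free catalyst + target (k = 4.40 /M/s, Ea = 49.0 kJ/mol)
    substrate → uncatalysed product (k = 1.40 × 10⁻⁵ /s, Ea = 102 kJ/mol)
    free catalyst + target ⇌ idle complex, settled at all times (K = 280 /M, ΔH = −25.0 kJ/mol)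
    free catalyst → spent catalyst (k = 1.00 × 10⁻⁴ /s, Ea = 100 kJ/mol)
    (constants at 25 °C)

At 8.00 d the gap holds intermediate 53.4% and uncatalysed product 30.4%, with spent catalyst 100%. My 63.4% on the whole gap gave 31 points, but that pool was wider than the intermediate, so the closeness proves no dose.

**Next flask.** The neighbour with 8.0 × 10⁻⁵ M of free catalyst scales the dose to 1.82. The green plateau implies a pool of 44.3% as the charge meets it, so I expect 37.2%. The simulation gives 41.3%.

The data are simulated with made-up constants; noise was put on by code.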